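The easy step comes first: Z meets J and gives E, and J comes back unchanged unless it has turned into D.

Z 0.10 M; L 0.0950 M; J 5.0 mM; Q 56 µM

    Z + J → J + E (k1 = 11 M⁻¹ s⁻¹)
    J → D (k2 = 0.046 s⁻¹)
    L + Q.E → Q + G (k3 = 23 M⁻¹ s⁻¹)
    Q + E ⇌ Q.E (K4 = 1300 M⁻¹, k4 = 79000 M⁻¹ s⁻¹)

- the form that holds most of the catalyst when 50 % of the Z are converted (D / J)
- its share of the catalyst then
- apparent order in L when 50 % of the Z are converted (percent change of the rate of making G for one percent more L charged)
- factor on the rate of making G when 50 % of the Z are converted if L is charged twice over

Which numbers must be known well? Z is used, per Z, at 11 M⁻¹ s⁻¹ times [J], and J fades into D at 0.046 s⁻¹ whatever Z, L and Q do. The curve of [J] therefore acts on Z through the area under it, and a mean of [J] over the time elapsed carries the same effect without error. Let 1.20 be the first constant times the J charged, 5.0 mM, over the fading constant. This is the reach of the catalyst, the natural logarithm of the drop in Z that J delivers over its whole life. At 50 % conversion the faded share is the logarithm of two over the reach. One percent off in either constant or in the J charged moves that share by one percent of itself, while the charge of Z cancels and L and Q do not enter. So the form holding most of the catalyst then is D, at 58.0 %; this share is lost catalyst outside the working round, not a resting state, as step 2 has no way back.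

For the order, the binding constant matters little. E is then made at 1.16 mM s⁻¹, and L takes it through fully bound Q at 0.122 mM s⁻¹. Because E is made faster, it stands near the 0.0500 M of Z converted. Q.E, the resting state of Q, then holds 98.5 % of Q, and with half that binding constant it would hold 97.0 %. My order in L is 1.00, and my factor is 2.00.

The forecast gives D at 58 %, order 1 and factor 2, since “Q sits almost entirely as Q.E”.

The simulation gives D at 58.0 %, order 1.0 and factor 2.00. The half-life of Z by its step, 0.33 min at 0.161 min, is far shorter than that of L by its step, 9.1 min at 2.00 min. This flask runs in two stages: Z stands at 30.4 % of its charge after 2.00 min and 30.3 % after 20.0 min, against 30.1 % from the reach, while G climbs from 13.4 % to 69.7 % of the Z charged. In a second flask with twice the J the reach doubles, which puts the time to 50 % conversion at 0.395 of the first flask's, and that run reads 0.395.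

The numbers of this flask stand for no real mixture; the flask was simulated.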